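Decide first what you will carry from the blue run to the flask: the fractions of the charge, not the concentrations.

- blue: substrate 0.80 M; run made earlier
- flask: substrate 1.6 M; time 25 min

blue run (percent of the substrate charged)

| time / min | target / % | isomer of the product A / % |
|---|---|---|
| 0.167 | 25.2 | 27.1 |
| 0.500 | 37.0 | 19.2 |
| 0.833 | 39.2 | 17.4 |
| 1.33 | 38.7 | 16.5 |
| 2.00 | 39.5 | 16.1 |
| 2.50 | 39.6 | 17.0 |

(readings scatter by 0.5 percentage points)

1. share of target in target plus isomer of the product A at 1.2 s
2. share of target in target plus isomer of the product A at 40 s
3. share of target in target plus isomer of the product A at 25 min



Substrate is the one charge, so the fractions of it in the flask sum to one. Over the last four blue readings, target and isomer of the product A stay level, which gives the quantity to carry, the plateau share, meaning target divided by target plus isomer of the product A once both have stopped moving. The readings leave a remainder of the charge in forms they do not show: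

plateau share = 70.1%

remainder = 44.0%

Now climb the ladder of times. On the first rung, the blue share is 48.2% at 0.167 min and 65.8% at 0.500 min. Read from these two scattered blue readings, its gap to the plateau closes at a rate and half-life of

rate = 4.92 min⁻¹, half-life = 8.45 s

On the last rung, 25 min is far longer than that half-life, so the flask should stand at the plateau. Assuming first-order steps, which one charge cannot test, I reckon for the flask 24.9% at 1.2 s, 68.2% at 40 s and 70.1% at 25 min, the end being thermodynamic control.

The forecast differs from my reckoning, with 30%, 69% and 70.5% at these times, and it says that “1.2 s is poorly determined”.

The flask gives 35.1%, 67.9% and 70.4%.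

    isomer of the product A ⇌ substrate (k = 0.200 s⁻¹)
    substrate ⇌ target (K = 1.70, k = 0.0790 s⁻¹)
    target ⇌ isomer of the product A (K = 0.420, k = 0.00350 s⁻¹)
    target ⇌ isomer of the product B (K = 0.530, k = 0.260 s⁻¹)

The neighbouring flask, with 0.64 M of substrate in place of 1.6 M, takes the same reckoning: the blue plateau share of 70.1% and a remainder of 44.0%. At 25 min it gives a share of 70.4%. Its remainder is made of substrate at 23.2% and isomer of the product B at 20.9%, together 44.1% of its charge.

All runs were generated by integration for substances that don't exist; scatter was added.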